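## Retrosynthetic overview
1. The key C–C bond is made last. The diarylmethane is cut at CH2–C1' of the guaiacyl ring. The quinolone 7-carbaldehyde, as its N–H hydrazone, acts as a benzyl-anion equivalent (polarity-reversed formyl carbon). Nickel catalysis joins it to the electrophilic C–Br carbon of 4-bromo-2-methoxyphenol, and loss of N2 leaves the CH2 directly.
2. The 8-O-sulfate is installed before that coupling, while the molecule has only one phenol. No protecting group is needed anywhere, and the sulfate masks the chelating salicyl OH.
3. The formyl carbon comes from ortho-specific magnesium-mediated formylation of 8-hydroxy-3-methoxyquinolin-2(1H)-one, where C7 is the only free ortho site.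
4. Only one ring is built, the pyridone ring. It comes from N-acylation and Camps-type condensation of 2-amino-3-hydroxybenzaldehyde with methoxyacetyl chloride. Both benzene rings are bought.
5. The amino aldehyde comes from 3-hydroxy-2-nitrobenzaldehyde.

Assumption: scolopendrine has no stereocentre or stereogenic axis, so the SMILES defines one achiral compound and no stereocontrol is needed; the target is delivered as the free hydrogen sulfate as drawn.

## Route

Step 1
Reactants: 1 3-hydroxy-2-nitrobenzaldehyde
Product: 2 2-amino-3-hydroxybenzaldehyde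
Conditions: H2 (1 atm), 10% Pd/C, EtOAc, rt, stopped at 3 equiv H2; filtered, concentrated cold, used the same day
Reagents that add atoms: none
Why: In this catalytic hydrogenation (nitro reduction) under neutral conditions at 1 atm, the nitro group takes up hydrogen far faster than the hydrogen-bonded aryl aldehyde, as in the usual preparation of o-aminobenzaldehydes for Friedländer chemistry.

Step 2
Reactants: 2 2-amino-3-hydroxybenzaldehyde; 3 methoxyacetyl chloride (2.3 equiv)
Product: 6 8-hydroxy-3-methoxyquinolin-2(1H)-one, via diacylated aldehyde 4 (not isolated), via hydroxy amide 5 (not isolated)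
Conditions: pyridine, DMAP (cat.), CH2Cl2, 0 °C to rt; evaporate; NaOMe (4 equiv), MeOH, 65 °C; 1 M HCl to pH 4
Reagents that add atoms: methoxyacetyl chloride (3), COCC(=O)Cl
Why: After N,O-diacylation, a Camps-type intramolecular aldol (Knoevenagel) condensation follows, in which methoxide transesterifies the aryl ester of 4 to give 5, the amide alpha-CH2 adds to the ortho aldehyde in a six-membered closure, and dehydration to the aromatic 2-quinolone makes the sequence irreversible.

Step 3
Reactants: 6 8-hydroxy-3-methoxyquinolin-2(1H)-one
Product: 7 8-hydroxy-3-methoxy-2-oxo-1,2-dihydroquinoline-7-carbaldehyde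
Conditions: MgCl2 (anhydrous, 3 equiv), Et3N (6 equiv), (CH2O)n (8 equiv), MeCN, 82 °C; 1 M HCl
Reagents that add atoms: paraformaldehyde (reacts as formaldehyde), C=O
Why: In this Casnati–Skattebøl ortho-formylation the magnesium phenoxide delivers coordinated formaldehyde only to the ortho carbon, which here is C7 alone (the para site C5 is untouched), and hydride transfer to a second formaldehyde raises the new benzylic alkoxide to the aldehyde.

Step 4
Reactants: 7 8-hydroxy-3-methoxy-2-oxo-1,2-dihydroquinoline-7-carbaldehyde
Product: 8 tributylammonium 7-formyl-3-methoxy-2-oxo-1,2-dihydroquinolin-8-yl sulfate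
Conditions: Bu3N·SO3 (2 equiv), MeCN, 80 °C; SiO2, CH2Cl2/MeOH
Reagents that add atoms: tributylsulfoammonium betaine (Bu3N·SO3), CCCC[N+](CCCC)(CCCC)S(=O)(=O)[O-]
Why: This is phenol O-sulfation by SO3 transfer from a trialkylamine–SO3 complex, in which the only phenol present is sulfated, any N-sulfonation of the lactam reverts on work-up, and the lipophilic ammonium salt is soluble in organic solvents and can be chromatographed.

Step 5
Reactants: 8 tributylammonium 7-formyl-3-methoxy-2-oxo-1,2-dihydroquinolin-8-yl sulfate; 9 4-bromo-2-methoxyphenol (2 equiv)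
Product: 12 scolopendrine, via hydrazone salt 10 (not isolated), via scolopendrine tributylammonium salt 11 (not isolated)
Conditions: N2H4·H2O (1.2 equiv), THF, rt; then 9, Ni(cod)2 (10 mol %), PMe3 (20 mol %), DBU (5 equiv), THF/1,4-dioxane, 80 °C, Ar; sulfonic acid resin (H+ form), MeOH/H2O, 0 °C; C18, lyophilise
Reagents that add atoms: 4-bromo-2-methoxyphenol (9), COc1cc(Br)ccc1O; hydrazine hydrate, NN.O (its nitrogens are carried only by 10 and leave as N2)
Why: In this nickel-catalysed deoxygenative (Wolff–Kishner-type) cross-coupling of an N-unsubstituted hydrazone with an aryl bromide, the hydrazone turns the formerly electrophilic formyl carbon into a benzyl-carbanion equivalent that is passed to the aryl–nickel bromide formed when zerovalent nickel inserts into 9, reductive elimination and base-induced loss of N2 give the CH2 link directly, the sulfate monoanion blocks salicyl-type N,O-chelation of divalent nickel and is inert to base, hydrazine and zerovalent nickel, and the phenol and lactam N–H only consume DBU, as bromophenols do in other basic cross-couplings.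

## Compound list
1 | 3-hydroxy-2-nitrobenzaldehyde | O=Cc1cccc(O)c1[N+](=O)[O-] | starting material
2 | 2-amino-3-hydroxybenzaldehyde | Nc1c(O)cccc1C=O | intermediate
3 | methoxyacetyl chloride | COCC(=O)Cl | starting material
4 | 3-formyl-2-[(methoxyacetyl)amino]phenyl methoxyacetate | COCC(=O)Nc1c(C=O)cccc1OC(=O)COC | intermediate
5 | N-(2-formyl-6-hydroxyphenyl)-2-methoxyacetamide | COCC(=O)Nc1c(O)cccc1C=O | intermediate
6 | 8-hydroxy-3-methoxyquinolin-2(1H)-one | COc1cc2cccc(O)c2[nH]c1=O | intermediate
7 | 8-hydroxy-3-methoxy-2-oxo-1,2-dihydroquinoline-7-carbaldehyde | COc1cc2ccc(C=O)c(O)c2[nH]c1=O | intermediate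
8 | tributylammonium 7-formyl-3-methoxy-2-oxo-1,2-dihydroquinolin-8-yl sulfate | COc1cc2ccc(C=O)c(OS(=O)(=O)[O-])c2[nH]c1=O.CCCC[NH+](CCCC)CCCC | intermediate
9 | 4-bromo-2-methoxyphenol | COc1cc(Br)ccc1O | starting material
10 | tributylammonium 7-[(E)-hydrazinylidenemethyl]-3-methoxy-2-oxo-1,2-dihydroquinolin-8-yl sulfate | COc1cc2ccc(/C=N/N)c(OS(=O)(=O)[O-])c2[nH]c1=O.CCCC[NH+](CCCC)CCCC | intermediate
11 | scolopendrine tributylammonium salt (cation partly exchanged for protonated DBU in the pot) | COc1cc(Cc2ccc3cc(OC)c(=O)[nH]c3c2OS(=O)(=O)[O-])ccc1O.CCCC[NH+](CCCC)CCCC | intermediate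
12 | scolopendrine, 7-(4-hydroxy-3-methoxybenzyl)-3-methoxy-2-oxo-1,2-dihydroquinolin-8-yl hydrogen sulfate (achiral) | COc1cc(Cc2ccc3cc(OC)c(=O)[nH]c3c2OS(=O)(=O)O)ccc1O | target

## Totals and risks
Total step count: 5.
Longest linear sequence: 5 steps (1 → 2 → 6 → 7 → 8 → 12). Compounds 3 and 9 are bought.

**Step 5 is the most likely to fail.**
- The valuable hydrazone is the limiting partner, whereas it is normally used in excess.
- It is ionic and carries an ortho substituent.
- The aryl bromide reacts as an electron-rich phenoxide, which slows oxidative addition.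
- Azine formation, plain Wolff–Kishner reduction to the 7-methyl compound and N-arylation all compete.

The fallback sets out from 8 and comes back at 12. It abandons nickel and the free hydrazone and makes the same bond by the metal-free Barluenga–Valdés reductive coupling of a sulfonylhydrazone with a boronic acid. TsNHNH2 in MeOH at rt converts 8 into the N-tosylhydrazone tributylammonium salt F1. Heating F1 with 4-(benzyloxy)-3-methoxyphenylboronic acid (COc1cc(B(O)O)ccc1OCc1ccccc1) and K2CO3 in 1,4-dioxane at 110 °C brings about loss of sulfinate and N2, an aryl 1,2-shift from boron and protodeboronation. This gives O-benzylscolopendrine potassium salt F2. The benzyl group is needed because a free phenol would be O-alkylated under these conditions. H2 with Pd/C in MeOH gives scolopendrine potassium salt F3. Cold dilute HCl followed by C18 desalting returns 12.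

**Step 3 is second.**
- Compound 6 is poorly soluble.
- Its C7 is deactivated by the para vinylogous lactam.
- The phenoxide and lactam nitrogen may bind magnesium as an unreactive chelate, as 8-hydroxyquinoline does.

The fallback sets out from 6 and comes back at 7. It replaces direct formylation by boron-templated ortho-hydroxymethylation followed by oxidation. PhB(OH)2, paraformaldehyde and catalytic propionic acid in refluxing toluene with water removal give the C7/O8-fused 2-phenyl-4H-1,3,2-dioxaborinine F4. Exchange with propane-1,3-diol frees 8-hydroxy-7-(hydroxymethyl)-3-methoxyquinolin-2(1H)-one F5. MnO2 in THF oxidises the benzylic alcohol to 7.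

**Step 2 is third.**
- The amine of 2 is hindered and deactivated.
- Compound 2 self-condenses on standing.
- The amide alpha-CH2 must be deprotonated in a substrate that is already a phenoxide.

The fallback sets out from 1, bypasses 2 and comes back at 6. It forms C3=C4 before the nitrogen is unmasked. Aldol condensation of 1 with methyl methoxyacetate (NaOMe, MeOH/THF, 0 °C to rt) gives methyl (Z)-3-(3-hydroxy-2-nitrophenyl)-2-methoxyacrylate F6. Iron powder in AcOH at 100 °C reduces it to the (Z)-amino ester F7. The hot acid isomerises the push–pull alkene to the (E)-amino ester F8, which lactamises to 6.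

## Further compounds
F1 | step 5 | tributylammonium 3-methoxy-2-oxo-7-[(E)-(2-tosylhydrazinylidene)methyl]-1,2-dihydroquinolin-8-yl sulfate | COc1cc2ccc(/C=N/NS(=O)(=O)c3ccc(C)cc3)c(OS(=O)(=O)[O-])c2[nH]c1=O.CCCC[NH+](CCCC)CCCC
F2 | step 5 | potassium 7-[4-(benzyloxy)-3-methoxybenzyl]-3-methoxy-2-oxo-1,2-dihydroquinolin-8-yl sulfate | COc1cc(Cc2ccc3cc(OC)c(=O)[nH]c3c2OS(=O)(=O)[O-])ccc1OCc1ccccc1.[K+]
F3 | step 5 | scolopendrine potassium salt | COc1cc(Cc2ccc3cc(OC)c(=O)[nH]c3c2OS(=O)(=O)[O-])ccc1O.[K+]
F4 | step 3 | 2-phenyl-4H-1,3,2-dioxaborinine fused at C7 (CH2) and O8 of 3-methoxyquinolin-2(1H)-one | COc1cc2ccc3c(OB(c4ccccc4)OC3)c2[nH]c1=O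
F5 | step 3 | 8-hydroxy-7-(hydroxymethyl)-3-methoxyquinolin-2(1H)-one | COc1cc2ccc(CO)c(O)c2[nH]c1=O
F6 | step 2 | methyl (Z)-3-(3-hydroxy-2-nitrophenyl)-2-methoxyacrylate | COC(=O)/C(OC)=C/c1cccc(O)c1[N+](=O)[O-]
F7 | step 2 | methyl (Z)-3-(2-amino-3-hydroxyphenyl)-2-methoxyacrylate | COC(=O)/C(OC)=C/c1cccc(O)c1N
F8 | step 2 | methyl (E)-3-(2-amino-3-hydroxyphenyl)-2-methoxyacrylate | COC(=O)/C(OC)=C\c1cccc(O)c1N
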